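**Retrosynthetic overview**
1. The target is the acetate of allylic alcohol 19, which comes from enedione 18 by 1,2-reduction at C4; hydride should arrive anti to the endo aryl group. 18 comes from the saturated diketone 16 by dehydrogenation across C2–C3.
2. Key disconnection of 16: the C6–aryl bond and the C4–C5 bond in one operation. An aryl–copper reagent adds to C6 of the 2-methoxycyclopent-2-enone 12, and the C5 enolate acylates itself with the ester at the end of the C1 side chain (C2–C3–C4).
3. Enabling feature: C5 is at once the methoxy-bearing bridgehead, the α-carbon of the C8 ketone in the five-membered ring C1–C8–C5–C6–C7, and the neighbour of the aryl-bearing C6. C4=O and C8=O are 1,3 across C5, so an enol ether C5(OMe)=C6 plus an ester at C4 is the retron for conjugate addition followed by enolate acylation.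
4. 12 comes from keto ester 8 (C5 oxidation to the diosphenol, then O-methylation); 8 from ketone 4 by Michael quaternisation at C1; 4 from 3-methylcyclopentenone by asymmetric conjugate reduction and allylation. C7 is the only centre set by a catalyst; C1, C6, C5 and C4 are relayed from it.
5. Ring order: the cyclopentane ring (from 1) and the aryl ring (from 13) are bought; the six-membered ring C1–C2–C3–C4–C5–C8 is closed last, in step 6, and completes the bicyclo[3.2.1]octane.

Key step: step 6

Remark: atoms are numbered as in the bicyclo[3.2.1]oct-2-ene core of the target throughout, also in monocyclic precursors (C1 allyl bridgehead, C2=C3, C4, C5 methoxy bridgehead, C6 aryl, C7 methyl, C8 bridging carbonyl; endo = toward the C2–C3–C4 bridge). Methyl 2-methoxyacrylate and 3,4,5-trimethoxyphenylmagnesium bromide (THF solution) are taken as catalogue reagents.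

**Step 1**
Reactants: 1 3-methylcyclopent-2-en-1-one; 2 allyl bromide
Product: 4 (2R,3S)-2-allyl-3-methylcyclopentan-1-one (trans), via diphenylsilyl enol ether 3 (not isolated)
Conditions: CuCl (5 mol %), NaOtBu (5 mol %), p-tol-BINAP (5 mol %, the antipode that gives 3S), Ph2SiH2, toluene, 0 °C; then 2, Bu4N[Ph3SiF2], CH2Cl2, rt
Reagents that add atoms: none
Why: Copper hydride asymmetric conjugate reduction of the β-methyl enone should fix C7 under catalyst control and leave the enol silane on the C1 side, and its fluoride-triggered enolate alkylation should bring the allyl group in trans to the new methyl group.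

**Step 2**
Reactants: 4 (2R,3S)-2-allyl-3-methylcyclopentan-1-one; 5 methyl 2-methoxyacrylate
Product: 8 methyl 3-[(1R,2S)-1-allyl-2-methyl-5-oxocyclopentyl]-2-methoxypropanoate (both epimers at the ester α-carbon), via N-benzyl imine 6 (not isolated), via adduct imine 7 (not isolated)
Conditions: BnNH2, 4 Å MS, toluene, rt; 5 (3 equiv), neat, 70 °C; then 10% aq AcOH, THF, rt
Reagents that add atoms: none
Why: Aza-ene-type Michael addition of the more substituted secondary enamine tautomer of imine 6 (the deracemising-alkylation reaction of 2-substituted cycloalkanone imines) should alkylate the substituted α-carbon C1 on the face anti to the C7 methyl group, so that the quaternary centre carries allyl cis and the ester chain trans to methyl, while the ester α-carbon forms as both epimers and is erased in step 7.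

**Step 3**
Reactants: 8 methyl 3-[(1R,2S)-1-allyl-2-methyl-5-oxocyclopentyl]-2-methoxypropanoate
Product: 9 methyl 3-[(1R,2S,4E)-1-allyl-4-(dimethylaminomethylidene)-2-methyl-5-oxocyclopentyl]-2-methoxypropanoate
Conditions: tBuOCH(NMe2)2, toluene, 90 °C
Reagents that add atoms: tert-butoxybis(dimethylamino)methane (Bredereck's reagent), CN(C)C(OC(C)(C)C)N(C)C
Why: Aminomethylenation of a ketone α-methylene with Bredereck's reagent can take place only at C5, the single α-CH2 left once C1 is quaternary.

**Step 4**
Reactants: 9 enaminone from step 3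
Product: 11 methyl 3-[(1R,5S)-1-allyl-3-hydroxy-5-methyl-2-oxocyclopent-3-en-1-yl]-2-methoxypropanoate (diosphenol), via dioxetane 10 (not isolated)
Conditions: O2, visible light, tetraphenylporphyrin (cat.), CH2Cl2, −78 °C, then rt
Reagents that add atoms: oxygen, O=O
Why: Singlet-oxygen [2+2] cleavage of the electron-rich enaminone double bond through dioxetane 10 should give the 1,2-dione, which can enolise only toward C6 because C1 is quaternary, and the monosubstituted allyl alkene does not react with singlet oxygen.

**Step 5**
Reactants: 11 diosphenol from step 4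
Product: 12 methyl 3-[(1R,5S)-1-allyl-3-methoxy-5-methyl-2-oxocyclopent-3-en-1-yl]-2-methoxypropanoate
Conditions: Me2SO4, K2CO3, acetone, reflux
Reagents that add atoms: dimethyl sulfate, COS(=O)(=O)OC
Why: Williamson-type O-methylation of the acidic diosphenol with the hard electrophile dimethyl sulfate should fix the C5=C6 enol as its methyl ether, the Michael acceptor of the key step.

**Step 6**
Reactants: 12 2-methoxy-enone ester from step 5; 13 3,4,5-trimethoxyphenylmagnesium bromide
Product: 16 1-allyl-3,5-dimethoxy-7-methyl-6-(3,4,5-trimethoxyphenyl)bicyclo[3.2.1]octane-4,8-dione (6-endo-aryl; 7-exo-methyl; C1, C5, C6, C7 as in the target; both C3 epimers), via bromomagnesium enolate 14 (not isolated), via lithium enolate 15 (not isolated)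
Conditions: 13 (1.2 equiv), CuBr·SMe2 (10 mol %), THF, −40 °C; then LiN(SiMe3)2 (1.2 equiv), −40 to 0 °C; AcOH, −40 °C
Reagents that add atoms: none
Why: Copper-catalysed conjugate transfer of the aryl group from 13 to C6 of the 2-methoxy-enone should give bromomagnesium enolate 14, whose C5 attacks the ester carbonyl C4 of the chain on C1; loss of methoxide gives the 1,3-diketone, which LiN(SiMe3)2 deprotonates at C3, its only acidic position, to enolate 15, so that the condensation is driven like any Dieckmann reaction. The closest known reaction types are the tandem cuprate conjugate addition–Dieckmann cyclisation and the α,α'-annulation of cyclopentanones to bicyclo[3.2.1]octane-2,8-diones. The only ring closed is the six-membered ring C1–C2–C3–C4–C5–C8, by 6-(enolendo)-exo-trig attack of the enolate carbon on the ester. C6 is set by the neighbouring C7 methyl group (aryl enters anti, as in cuprate additions to 4-substituted cyclopentenones); C5 is set by the tether, because the chain sits on C1 on the face anti to methyl and can reach C5 only there, which puts the methoxy group exo and the aryl group endo under the new bridge; C3 forms as both epimers and is removed in step 7. The step needs 1,4- over 1,2-addition and C- over O-acylation: the C8 carbonyl is flanked by quaternary C1 and copper catalysis at low temperature favours the conjugate path, and an enol lactone from O-acylation would stay a reversible acyl donor that is funnelled to the C-acylated product once this is trapped as enolate 15.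

**Step 7**
Reactants: 16 saturated diketone from step 6
Product: 18 1-allyl-3,5-dimethoxy-7-methyl-6-(3,4,5-trimethoxyphenyl)bicyclo[3.2.1]oct-2-ene-4,8-dione (C1, C5, C6, C7 as in the target), via trimethylsilyl enol ether 17 (not isolated)
Conditions: Me3SiOTf, Et3N, CH2Cl2, 0 °C; then Pd(OAc)2 (1.1 equiv), MeCN, rt
Reagents that add atoms: none
Why: Saegusa–Ito oxidation, in which soft enolisation can take place only at C3 (C8 has no α-hydrogen) and β-hydride elimination from C2 gives the conjugated enol ether, so that both C3 epimers should converge on one enedione.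

**Step 8**
Reactants: 18 enedione from step 7
Product: 19 (1S,4R,5S,6R,7S)-1-allyl-4-hydroxy-3,5-dimethoxy-7-methyl-6-(3,4,5-trimethoxyphenyl)bicyclo[3.2.1]oct-2-en-8-one
Conditions: NaBH4, CeCl3·7H2O, MeOH, −78 °C
Reagents that add atoms: none
Why: Luche reduction should reduce the conjugated C4 carbonyl 1,2 in preference to the non-conjugated C8 ketone shielded by two quaternary bridgeheads, with hydride arriving from the C8 side of C4 because the endo aryl group on C6 covers the opposite face, so that the hydroxyl ends cis to the aryl-bearing bridge (4R).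

**Step 9**
Reactants: 19 allylic alcohol from step 8
Product: 20 (1S,4R,5S,6R,7S)-1-allyl-3,5-dimethoxy-7-methyl-8-oxo-6-(3,4,5-trimethoxyphenyl)bicyclo[3.2.1]oct-2-en-4-yl acetate (CNP0181407.1)
Conditions: Ac2O, pyridine, DMAP (cat.), CH2Cl2, rt
Reagents that add atoms: acetic anhydride, CC(=O)OC(C)=O
Why: DMAP-catalysed acetylation of the secondary allylic alcohol takes place at oxygen with retention at C4 and should not touch the enol ether or the hindered ketone.

**Compound list**
1 | 3-methylcyclopent-2-en-1-one | CC1=CC(=O)CC1 | starting material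
2 | allyl bromide | C=CCBr | starting material
3 | (S)-[(3-methylcyclopent-1-en-1-yl)oxy]diphenylsilane (not isolated) | C[C@H]1CCC(O[SiH](c2ccccc2)c2ccccc2)=C1 | intermediate
4 | (2R,3S)-2-allyl-3-methylcyclopentan-1-one | O=C1CC[C@H](C)[C@H]1CC=C | intermediate
5 | methyl 2-methoxyacrylate | C=C(OC)C(=O)OC | starting material
6 | N-benzyl imine of 4 (not isolated) | C(c1ccccc1)N=C1CC[C@H](C)[C@H]1CC=C | intermediate
7 | N-benzyl imine of 8 (not isolated) | C(c1ccccc1)N=C1CC[C@H](C)[C@@]1(CC=C)CC(OC)C(=O)OC | intermediate
8 | methyl 3-[(1R,2S)-1-allyl-2-methyl-5-oxocyclopentyl]-2-methoxypropanoate, both epimers at the ester α-carbon | O=C1CC[C@H](C)[C@@]1(CC=C)CC(OC)C(=O)OC | intermediate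
9 | methyl 3-[(1R,2S,4E)-1-allyl-4-(dimethylaminomethylidene)-2-methyl-5-oxocyclopentyl]-2-methoxypropanoate | O=C1/C(=C/N(C)C)C[C@H](C)[C@@]1(CC=C)CC(OC)C(=O)OC | intermediate
10 | spiro-dioxetane from 9 and singlet oxygen (not isolated) | O=C1C2(OOC2N(C)C)C[C@H](C)[C@@]1(CC=C)CC(OC)C(=O)OC | intermediate
11 | methyl 3-[(1R,5S)-1-allyl-3-hydroxy-5-methyl-2-oxocyclopent-3-en-1-yl]-2-methoxypropanoate | O=C1C(O)=C[C@H](C)[C@@]1(CC=C)CC(OC)C(=O)OC | intermediate
12 | methyl 3-[(1R,5S)-1-allyl-3-methoxy-5-methyl-2-oxocyclopent-3-en-1-yl]-2-methoxypropanoate | O=C1C(OC)=C[C@H](C)[C@@]1(CC=C)CC(OC)C(=O)OC | intermediate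
13 | 3,4,5-trimethoxyphenylmagnesium bromide | COc1cc([Mg]Br)cc(OC)c1OC | starting material
14 | bromomagnesium enolate of the conjugate adduct, aryl trans to methyl (not isolated) | C=CC[C@]1(CC(OC)C(=O)OC)C(O[Mg]Br)=C(OC)[C@@H](c2cc(OC)c(OC)c(OC)c2)[C@@H]1C | intermediate
15 | lithium C3=C4 enolate of 16 (not isolated) | C=CC[C@]12CC(OC)=C(O[Li])[C@](OC)(C1=O)[C@@H](c1cc(OC)c(OC)c(OC)c1)[C@@H]2C | intermediate
16 | 1-allyl-3,5-dimethoxy-7-methyl-6-(3,4,5-trimethoxyphenyl)bicyclo[3.2.1]octane-4,8-dione, 6-endo-aryl, 7-exo-methyl, both C3 epimers | C=CC[C@]12CC(OC)C(=O)[C@](OC)(C1=O)[C@@H](c1cc(OC)c(OC)c(OC)c1)[C@@H]2C | intermediate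
17 | C3=C4 trimethylsilyl enol ether of 16 (not isolated) | C=CC[C@]12CC(OC)=C(O[Si](C)(C)C)[C@](OC)(C1=O)[C@@H](c1cc(OC)c(OC)c(OC)c1)[C@@H]2C | intermediate
18 | 1-allyl-3,5-dimethoxy-7-methyl-6-(3,4,5-trimethoxyphenyl)bicyclo[3.2.1]oct-2-ene-4,8-dione, 6-endo-aryl, 7-exo-methyl | C=CC[C@]12C=C(OC)C(=O)[C@](OC)(C1=O)[C@@H](c1cc(OC)c(OC)c(OC)c1)[C@@H]2C | intermediate
19 | (1S,4R,5S,6R,7S)-1-allyl-4-hydroxy-3,5-dimethoxy-7-methyl-6-(3,4,5-trimethoxyphenyl)bicyclo[3.2.1]oct-2-en-8-one | C=CC[C@]12C=C(OC)[C@@H](O)[C@](OC)(C1=O)[C@@H](c1cc(OC)c(OC)c(OC)c1)[C@@H]2C | intermediate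
20 | (1S,4R,5S,6R,7S)-1-allyl-3,5-dimethoxy-7-methyl-8-oxo-6-(3,4,5-trimethoxyphenyl)bicyclo[3.2.1]oct-2-en-4-yl acetate | C=CC[C@]12C=C(OC)[C@@H](OC(C)=O)[C@](OC)(C1=O)[C@@H](c1cc(OC)c(OC)c(OC)c1)[C@@H]2C | target

**Totals**
Total step count: 9. Longest linear sequence: 9 steps (from 1).

**Steps most likely to fail**

Step 6. The aryl transfer to the donor-substituted (α-methoxy) enone may be slow, so that 1,2-addition competes. The bridging acylation may also stall through O-acylation to an enol lactone or through reversal of the Claisen closure before the product is deprotonated. The fallback sets out from 12. The copper-catalysed addition of 13 is run with Me3SiCl (THF, −78 °C) and the trimethylsilyl enol ether of the conjugate adduct F1 is isolated. Its ester is reduced with iBu2AlH at −78 °C, the ketone being masked as the enol ether, to the aldehyde F2. The C4–C5 bond is then closed by an intramolecular Mukaiyama aldol reaction (BF3·OEt2, CH2Cl2, −78 °C), which is not reversible under these conditions, to the bicyclic aldol F3 (mixture at C3 and C4). Oxidation with Dess–Martin periodinane comes back to the route at 16.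

Step 8. Hydride transfer to the strained C8 bridging ketone may compete with reduction at C4 (loss of chemoselectivity). The fallback sets out from 18. Both carbonyl groups are reduced with excess NaBH4 and CeCl3·7H2O (MeOH, 0 °C) to the 4,8-diol F4, with the same facial bias at C4. Only the allylic C4 hydroxyl is then acetylated (Ac2O, pyridine, 0 °C), because the C8 hydroxyl lies between two quaternary bridgeheads, to the hydroxy acetate F5. Re-oxidation of C8 with Dess–Martin periodinane comes back to the route at 20.

Step 2. Carbon–carbon bond formation between the hindered secondary enamine and the weakly electrophilic α-methoxyacrylate may be slow, with competing alkylation at C5 or polymerisation of the acrylate. The fallback sets out from 4. Silylation under equilibrating conditions (Me3SiCl, NaI, Et3N, MeCN) should give mainly the tetrasubstituted trimethylsilyl enol ether F6. MeLi (THF, 0 °C) releases the regiodefined lithium enolate, and its Michael addition to 5 at −78 °C, anti to the methyl group, comes back to the route at 8.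

**Further compounds**
F1 | step 6 | trimethylsilyl enol ether (C5=C8) of the conjugate adduct of 12 and 13, aryl trans to methyl | C=CC[C@]1(CC(OC)C(=O)OC)C(O[Si](C)(C)C)=C(OC)[C@@H](c2cc(OC)c(OC)c(OC)c2)[C@@H]1C
F2 | step 6 | aldehyde from F1 (side chain CH2–CH(OMe)–CHO), silyl enol ether retained | C=CC[C@]1(CC(OC)C=O)C(O[Si](C)(C)C)=C(OC)[C@@H](c2cc(OC)c(OC)c(OC)c2)[C@@H]1C
F3 | step 6 | 1-allyl-4-hydroxy-3,5-dimethoxy-7-methyl-6-(3,4,5-trimethoxyphenyl)bicyclo[3.2.1]octan-8-one, mixture at C3 and C4 | C=CC[C@]12CC(OC)C(O)[C@](OC)(C1=O)[C@@H](c1cc(OC)c(OC)c(OC)c1)[C@@H]2C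
F4 | step 8 | 1-allyl-3,5-dimethoxy-7-methyl-6-(3,4,5-trimethoxyphenyl)bicyclo[3.2.1]oct-2-ene-4,8-diol, 4R, C8 either epimer | C=CC[C@]12C=C(OC)[C@@H](O)[C@](OC)(C1O)[C@@H](c1cc(OC)c(OC)c(OC)c1)[C@@H]2C
F5 | step 8 | 4-acetate of F4 with free C8 hydroxyl | C=CC[C@]12C=C(OC)[C@@H](OC(C)=O)[C@](OC)(C1O)[C@@H](c1cc(OC)c(OC)c(OC)c1)[C@@H]2C
F6 | step 2 | (S)-[(2-allyl-3-methylcyclopent-1-en-1-yl)oxy]trimethylsilane | C[C@H]1CCC(O[Si](C)(C)C)=C1CC=C
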